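**Retrosynthetic overview**
- The target comes from its 5,7-di-O-allyl ether by Pd-catalysed deallylation. Rings A and B are bought (phloroacetophenone, p-anisaldehyde). Only ring C is built, and it is built last.
- Ring C comes from a Claisen–Schmidt / Algar–Flynn–Oyamada sequence on an acetophenone that already carries the finished (S)-side chain.
- The (S)-carbinol comes from CBS reduction of the enone ArCH2–CO–C(Me)=CH2.
- The key C–C disconnection is Ar–CH2. The ring C–H of phloroacetophenone diallyl ether (donor carbon) is joined to the enolonium (alpha-carbonyl cation) of methyl isopropenyl ketone. The enolonium is made from the enol silane with PhI(OH)OTs/BF3·OEt2.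

Assumption: the SMILES is taken as binding. Its single stereocentre (C-2'' of the side chain) reads as (S), and "brevicornum" is taken only as the plant source in the name.

**Step 1**
Reactants: 1 2,4,6-trihydroxyacetophenone
Product: 2 1-[2-hydroxy-4,6-bis(prop-2-enyloxy)phenyl]ethanone
Conditions: allyl bromide (2.1 equiv), K2CO3 (2.2 equiv), acetone, reflux, 12 h
Reagents that add atoms: allyl bromide, C=CCBr
Why: Williamson etherification in which one ortho hydroxyl stays free because its strong hydrogen bond to the acetyl carbonyl lowers its nucleophilicity, so two equivalents of allyl bromide cap only the para hydroxyl and one of the two equivalent ortho hydroxyls.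

**Step 2**
Reactants: 3 3-methylbut-3-en-2-one (methyl isopropenyl ketone)
Product: 4 3-methyl-2-(trimethylsilyloxy)buta-1,3-diene
Conditions: TMSOTf (1.1 equiv), Et3N (1.3 equiv), Et2O, 0 °C, 1 h; pentane extraction, distillation
Reagents that add atoms: trimethylsilyl triflate, C[Si](C)(C)OS(=O)(=O)C(F)(F)F
Why: Soft enolisation (silyl triflate plus tertiary amine) of a ketone whose only enolisable position is the methyl group gives the cross-conjugated 2-silyloxydiene as a single regioisomer.

**Step 3 (key step)**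
Reactants: 2 1-[2-hydroxy-4,6-bis(prop-2-enyloxy)phenyl]ethanone; 4 3-methyl-2-(trimethylsilyloxy)buta-1,3-diene
Product: 6 1-[3-acetyl-2-hydroxy-4,6-bis(prop-2-enyloxy)phenyl]-3-methylbut-3-en-2-one, via enolonium tosylate 5 (not isolated)
Conditions: PhI(OH)OTs (1.5 equiv), BF3·OEt2 (1.5 equiv, Lewis acid activator), CH2Cl2, −78 °C; 4 (1.5 equiv), 10 min; then 2 (1.0 equiv), −78 to −40 °C; cold aq NaHCO3 quench
Reagents that add atoms: none
Why: Proposed new method: BF3-activated PhI(OH)OTs converts enol silane 4 at −78 °C into the O-bound trivalent-iodine enolate 5, whose terminal CH2 has become an acceptor carbon, and the most nucleophilic ring position of 2 (C-3, ortho to the chelated OH and para to an allyloxy group, the site where 2-hydroxy-4,6-dialkoxyacetophenones are iodinated, prenylated and C-glycosylated under BF3·OEt2) attacks it in an SN2'-type Friedel–Crafts step with loss of PhI, so that two natural donor carbons are joined, the closest known reaction type being the two-stage metal-free alpha-arylation of ketones through preformed enolonium species with indoles and other electron-rich (hetero)arenes, where oxidisable nucleophiles survive because the oxidant is consumed before they are added.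

**Step 4**
Reactants: 6 1-[3-acetyl-2-hydroxy-4,6-bis(prop-2-enyloxy)phenyl]-3-methylbut-3-en-2-one
Product: 7 1-{2-hydroxy-3-[(2S)-2-hydroxy-3-methylbut-3-enyl]-4,6-bis(prop-2-enyloxy)phenyl}ethanone
Conditions: (R)-Me-CBS [(3aR)-1-methyl-3,3-diphenyltetrahydro-1H,3H-pyrrolo[1,2-c][1,3,2]oxazaborole] (20 mol %), catecholborane (2.5 equiv), toluene, −78 °C, 12 h; aqueous work-up
Reagents that add atoms: none
Why: Corey–Bakshi–Shibata reduction in which the alpha-branched sp2 isopropenyl group plays the large and the CH2Ar group the small substituent, so the (R)-catalyst gives the (S)-carbinol (the same sense as (R)-catalyst giving (S)-1-phenylethanol), while the chelated, doubly ortho-substituted aryl ketone and the allyl ethers are inert to catecholborane at −78 °C.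

**Step 5**
Reactants: 7 1-{2-hydroxy-3-[(2S)-2-hydroxy-3-methylbut-3-enyl]-4,6-bis(prop-2-enyloxy)phenyl}ethanone; 8 4-methoxybenzaldehyde
Product: 10 3-hydroxy-8-[(2S)-2-hydroxy-3-methylbut-3-enyl]-2-(4-methoxyphenyl)-5,7-bis(prop-2-enyloxy)-4H-chromen-4-one, via chalcone 9 (not isolated)
Conditions: 8 (1.2 equiv), KOH (50% aq, base), EtOH, rt, 36 h; then MeOH, 30% H2O2 (6 equiv), 0 °C to rt; aq NH4Cl work-up
Reagents that add atoms: hydrogen peroxide, OO
Why: Claisen–Schmidt condensation gives the (E)-chalcone 9 and alkaline H2O2 then performs the Algar–Flynn–Oyamada oxidative cyclisation that closes ring C with its 3-OH, while the nucleophilic oxidant ignores the unactivated alkenes and the carbinol stereocentre, which bears no acidic hydrogen, is untouched.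

**Step 6**
Reactants: 10 3-hydroxy-8-[(2S)-2-hydroxy-3-methylbut-3-enyl]-2-(4-methoxyphenyl)-5,7-bis(prop-2-enyloxy)-4H-chromen-4-one
Product: 11 3,5,7-trihydroxy-8-[(2S)-2-hydroxy-3-methylbut-3-enyl]-2-(4-methoxyphenyl)-4H-chromen-4-one
Conditions: Pd(PPh3)4 (5 mol %), morpholine (10 equiv), THF, rt, Ar
Reagents that add atoms: none
Why: Tsuji–Trost-type deallylation in which zerovalent palladium ionises only the two aryl allyl ethers (phenoxide leaving groups) and morpholine captures the allyl fragments, under neutral conditions that neither ionise the free allylic alcohol nor provoke acid-induced ring closure onto the 7-OH, so the (S)-centre is retained.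

**Compound list**
1 | 2,4,6-trihydroxyacetophenone | CC(=O)c1c(O)cc(O)cc1O | starting material
2 | 1-[2-hydroxy-4,6-bis(prop-2-enyloxy)phenyl]ethanone | CC(=O)c1c(O)cc(OCC=C)cc1OCC=C | intermediate
3 | 3-methylbut-3-en-2-one | CC(=O)C(C)=C | starting material
4 | 3-methyl-2-(trimethylsilyloxy)buta-1,3-diene | C=C(C)C(=C)O[Si](C)(C)C | intermediate
5 | (3-methylbuta-1,3-dien-2-yloxy)(phenyl)(tosyloxy)-λ3-iodane, the enolonium tosylate formed in the flask | C=C(C)C(=C)OI(c1ccccc1)OS(=O)(=O)c1ccc(C)cc1 | intermediate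
6 | 1-[3-acetyl-2-hydroxy-4,6-bis(prop-2-enyloxy)phenyl]-3-methylbut-3-en-2-one | CC(=O)c1c(O)c(CC(=O)C(C)=C)c(OCC=C)cc1OCC=C | intermediate
7 | 1-{2-hydroxy-3-[(2S)-2-hydroxy-3-methylbut-3-enyl]-4,6-bis(prop-2-enyloxy)phenyl}ethanone | C=C(C)[C@@H](O)Cc1c(O)c(C(C)=O)c(OCC=C)cc1OCC=C | intermediate
8 | 4-methoxybenzaldehyde | COc1ccc(C=O)cc1 | starting material
9 | (E)-1-{2-hydroxy-3-[(2S)-2-hydroxy-3-methylbut-3-enyl]-4,6-bis(prop-2-enyloxy)phenyl}-3-(4-methoxyphenyl)prop-2-en-1-one, the chalcone formed in the flask | C=C(C)[C@@H](O)Cc1c(O)c(C(=O)/C=C/c2ccc(OC)cc2)c(OCC=C)cc1OCC=C | intermediate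
10 | 3-hydroxy-8-[(2S)-2-hydroxy-3-methylbut-3-enyl]-2-(4-methoxyphenyl)-5,7-bis(prop-2-enyloxy)-4H-chromen-4-one | C=C(C)[C@@H](O)Cc1c(OCC=C)cc(OCC=C)c2c(=O)c(O)c(-c3ccc(OC)cc3)oc12 | intermediate
11 | 3,5,7-trihydroxy-8-[(2S)-2-hydroxy-3-methylbut-3-enyl]-2-(4-methoxyphenyl)-4H-chromen-4-one | C=C(C)[C@@H](O)Cc1c(O)cc(O)c2c(=O)c(O)c(-c3ccc(OC)cc3)oc12 | target

**Total step count:** 6. **Longest linear sequence:** 5 (steps 1, 3, 4, 5, 6).

**Steps most likely to fail**

**Step 3.**
- Arene 2 is damped by its acetyl group.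
- The phenol could attack through oxygen or exchange onto iodine.
- Some C-5 isomer may form.
- Warm acid could close 6 to a 2-isopropenylbenzofuran.

The fallback sets out from 2 and comes back at 6. Commercial 2-methylbut-1-en-3-yne is treated with pyridine N-oxide and HNTf2 (1 equiv each) and (Ph3P)AuNTf2 (5 mol %) in 1,2-dichloroethane at rt. Markovnikov addition of the N-oxide oxygen followed by protodeauration gives the isolable salt 1-[(3-methylbuta-1,3-dien-2-yl)oxy]pyridinium bis(trifluoromethanesulfonyl)imide F1. This is an enolonium equivalent that needs neither an oxidant nor a Lewis acid. Heating F1 with 2 at 60–80 °C lets ring carbon C-3 displace pyridine at the terminal CH2 and delivers 6.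

**Step 4.**
- The bulky CH2Ar group may erode the large/small discrimination.
- 1,4-Reduction can compete.
- The free phenol consumes borane.

The fallback sets out from 6 and comes back at 7. Luche reduction (NaBH4, CeCl3·7H2O, MeOH, −40 °C) gives racemic 1-{2-hydroxy-3-(2-hydroxy-3-methylbut-3-enyl)-4,6-bis(prop-2-enyloxy)phenyl}ethanone F2. Sharpless kinetic resolution follows (Ti(OiPr)4, D-(−)-diisopropyl tartrate, t-BuOOH 0.6 equiv, 4 Å sieves, CH2Cl2, −20 °C). It epoxidises the fast-reacting (R)-enantiomer to 1-{2-hydroxy-3-[(2R)-2-hydroxy-2-[(2S)-2-methyloxiran-2-yl]ethyl]-4,6-bis(prop-2-enyloxy)phenyl}ethanone F3. The unreacted (S)-alcohol 7 is recovered, in at most 50% yield. 2-Methylalk-1-en-3-ols are among the best substrates for this resolution.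

**Step 5.**
- A 6'-alkoxy group on the chalcone is known to divert the oxidative cyclisation toward aurones.

The fallback sets out from 7 and comes back at 10.
- The condensation is stopped at chalcone 9, which is isolated.
- NaOAc in refluxing EtOH closes it by oxa-Michael addition, which the 6'-alkoxy group favours. This gives 8-[(2S)-2-hydroxy-3-methylbut-3-enyl]-2-(4-methoxyphenyl)-5,7-bis(prop-2-enyloxy)chroman-4-one F4 as C-2 epimers.
- TMSOTf/Et3N (CH2Cl2, 0 °C) gives 2-(4-methoxyphenyl)-8-[(2S)-3-methyl-2-(trimethylsilyloxy)but-3-enyl]-5,7-bis(prop-2-enyloxy)-4-(trimethylsilyloxy)-2H-chromene F5.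
- Rubottom oxidation follows (mCPBA 1.0 equiv, NaHCO3, CH2Cl2, −20 °C, then K2CO3/MeOH). It is selective for the electron-rich silyl enol ether and gives trans-3-hydroxy-8-[(2S)-2-hydroxy-3-methylbut-3-enyl]-2-(4-methoxyphenyl)-5,7-bis(prop-2-enyloxy)chroman-4-one F6.
- Brief H2O2/NaOH in MeOH dehydrogenates F6 to 10. Ring C is already closed at this point, so the aurone branch point of chalcone-epoxide opening is bypassed.

**Further compounds**
F1 | step 3 | 1-[(3-methylbuta-1,3-dien-2-yl)oxy]pyridinium bis(trifluoromethanesulfonyl)imide | C=C(C)C(=C)O[n+]1ccccc1.O=S(=O)([N-]S(=O)(=O)C(F)(F)F)C(F)(F)F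
F2 | step 4 | racemic 1-{2-hydroxy-3-(2-hydroxy-3-methylbut-3-enyl)-4,6-bis(prop-2-enyloxy)phenyl}ethanone | C=C(C)C(O)Cc1c(O)c(C(C)=O)c(OCC=C)cc1OCC=C
F3 | step 4 | 1-{2-hydroxy-3-[(2R)-2-hydroxy-2-[(2S)-2-methyloxiran-2-yl]ethyl]-4,6-bis(prop-2-enyloxy)phenyl}ethanone | C[C@]1(CO1)[C@H](O)Cc1c(O)c(C(C)=O)c(OCC=C)cc1OCC=C
F4 | step 5 | 8-[(2S)-2-hydroxy-3-methylbut-3-enyl]-2-(4-methoxyphenyl)-5,7-bis(prop-2-enyloxy)chroman-4-one (C-2 epimers) | C=C(C)[C@@H](O)Cc1c(OCC=C)cc(OCC=C)c2c1OC(c1ccc(OC)cc1)CC2=O
F5 | step 5 | 2-(4-methoxyphenyl)-8-[(2S)-3-methyl-2-(trimethylsilyloxy)but-3-enyl]-5,7-bis(prop-2-enyloxy)-4-(trimethylsilyloxy)-2H-chromene (C-2 epimers) | C=C(C)[C@@H](O[Si](C)(C)C)Cc1c(OCC=C)cc(OCC=C)c2c1OC(c1ccc(OC)cc1)C=C2O[Si](C)(C)C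
F6 | step 5 | trans-3-hydroxy-8-[(2S)-2-hydroxy-3-methylbut-3-enyl]-2-(4-methoxyphenyl)-5,7-bis(prop-2-enyloxy)chroman-4-one (both 2,3-trans diastereomers) | C=C(C)[C@@H](O)Cc1c(OCC=C)cc(OCC=C)c2c1OC(c1ccc(OC)cc1)C(O)C2=O
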